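Amounts come first, and the count to watch is that of nucleophile against electrophile.

| setting | green | grey | ochre |
|---|---|---|---|
| electrophile | 0.0020 M | 0.0020 M | 0.0020 M |
| nucleophile | 1.10 equiv | 1.10 equiv | 1.10 equiv |
| free base | 12.0 equiv | 3.00 equiv | 6.00 equiv |
| time | 50 s | 50 s | 50 s |

    electrophile + nucleophile ⇌ acid set free + target (K1 = 0.66, k1 = 28.9 M⁻¹ s⁻¹)
    nucleophile + acid set free ⇌ protonated nucleophile, settled at all times (K2 = 3.60 × 10⁶ M⁻¹)
    acid set free + free base ⇌ salt of the base (K3 = 34600 M⁻¹, k3 = 40.0 M⁻¹ s⁻¹)
    free base + target ⇌ idle adduct, settled at all times (K4 = 360 M⁻¹)
    target ⇌ isomer of the product (K5 = 1.32, k5 = 0.00230 s⁻¹)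

- part of the electrophile that has reacted at the end, green
- part of the electrophile that has reacted at the end, grey
- part of the electrophile that has reacted at the end, ochre
- what raising the equivalents of free base from its lowest to its highest value here does to the part of the electrophile that has reacted (changes below 5 percentage points count as none) (it rises / no change / it falls)

- what is said of target includes idle adduct
- run time (green): 50 s

My own reckoning builds the flask up one process at a time, with x the part of the electrophile reacted. The main step by itself is a balance with constant 0.66, and for 1.10 equiv of nucleophile it stops at x = 47.0%.

Adding the capture of acid changes the count. In grey, its constant times the starting nucleophile is 7900, far above unity, so acid set free ends up on a second nucleophile. Each electrophile then costs two nucleophiles, and the nucleophile becomes the limiting reagent despite its excess. This gives the two-for-one mark h, the nucleophile equivalents divided by two, as a part of the electrophile charged: 55.0%. Integrating the main step with nucleophile spent two at a time gives x0 = 53.1% at 50 s.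

Next comes the free base, which can return nucleophile through the trace of free acid. At x = 0.5, that acid is about 1.39 × 10⁻⁶ M. The main step then runs at 5.78 × 10⁻⁶ M s⁻¹, against 1.33 × 10⁻⁶ M s⁻¹ for salt formation in green and 3.33 × 10⁻⁷ M s⁻¹ in grey, with the free base taken at its charge. As nucleophile falls, the comparison drifts towards the base, since the main step slows while the acid rises. Held over the run as a rough estimate, these rates add 1.7 percentage points to h in green and 0.42 points in grey. The gap of 1.2 points is less than 5 points, so I expect no change.

The idle adduct and the isomer spend no nucleophile, and the half-life of free target by the forward rate of step 5 alone, 5.0 min, is longer than the run, so I add nothing to my number for them.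

The forecast gave 53.7% for green, 53.3% for grey and 53.5% for ochre, with no change, reasoning that “about two nucleophiles are used per electrophile”. That is the same count as mine, so the closeness of the two is no check.

The simulation gives 53.6% for green, 53.2% for grey and 53.4% for ochre: no change, with a change of 0.4 points. Green moves by 5 points when nucleophile goes to 0.987 equiv or 1.22 equiv, close on either side of its 1.10 equiv. In green, h less the free nucleophile left (4.71% of its charge), counted two to one, plus the salt (4.62 × 10⁻⁵ M) and the acid set free (2.74 × 10⁻⁶ M), counted likewise, comes to 53.6%.

A neighbour of green charged with 0.280 equiv of nucleophile has h = 14.0%, and the same balance on its end state gives 15.0%. The computed result is 15.0%.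

All constants are invented; the run is a simulation.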